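**Plan**

- Cuts: the two acetates go back to the 15,17-diol and C17 is raised to a methyl ester. Ring B is then opened at C9–C10, with an acetoxy group placed on C7. The chain is cut at C7–C8 into a ring A aldehyde (C1–C7, C10, C18–C20) and a chiral ynoate (C8, C9, C11–C17).
- Enabling feature: in ring B the alkene carbon C8 carries the oxygenated carbon C17, so at the ester level C8=C9 is a radical acceptor with C9 as its β-carbon. C10, the methyl-bearing quaternary carbon, is the Markovnikov end of a ring A alkene (C1=C10) and can be entered as a tertiary radical. A leaving group on C7 turns the cyclised enolate into the C7=C8 alkene.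
- Forward order: ring A is bought as a cyclohexenone and its C6–C7 arm is put on C5 by Claisen rearrangement. The arm aldehyde and the ynoate are joined at C7–C8 by vinylalumination–aldol. Ring B is closed last at C9–C10, then reduction and acetylation finish.
- Stereochemistry: C13 comes from (S)-citronellol. C5 comes from a Corey–Bakshi–Shibata reduction relayed by a suprafacial [3,3] shift. C10 and C9 are set in the ring closure, by C5 (trans ring fusion) and by the (Z)-alkene from syn hydroalumination.

Key step: step 9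

Remark: 2,4,4-trimethylcyclohex-2-en-1-one (1) is taken as a purchasable compound; otherwise it is one step from isobutyraldehyde and ethyl vinyl ketone.
Numbering: labdane numbering is used (ring A = C1–C5, C10; ring B = C5–C10; C17 on C8; side chain C11–C15 on C9 with methyl C16 on C13; C18, C19 on C4; C20 on C10).

**Route**

Step 1
Reactants: 1 2,4,4-trimethylcyclohex-2-en-1-one
Product: 2 (1R)-2,4,4-trimethylcyclohex-2-en-1-ol
Conditions: (S)-2-methyl-CBS-oxazaborolidine (10 mol%), catecholborane, toluene, −78 °C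
Reagents that add atoms: none
Why: Corey–Bakshi–Shibata reduction: the oxazaborolidine binds the carbonyl anti to the larger 2-methylvinyl flank and delivers hydride to one face, which for the (S)-catalyst should give the (R)-allylic alcohol, and catecholborane at low temperature leaves the trisubstituted alkene alone.

Step 2
Reactants: 2 (1R)-2,4,4-trimethylcyclohex-2-en-1-ol
Product: 4 ethyl 2-[(1S)-2,6,6-trimethylcyclohex-2-en-1-yl]acetate, via ketene acetal 3 (not isolated)
Conditions: MeC(OEt)3, EtCO2H (cat.), 140 °C, EtOH distilled off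
Reagents that add atoms: triethyl orthoacetate, CC(OCC)(OCC)OCC
Why: Johnson–Claisen rearrangement: ketene acetal 3 rearranges suprafacially, so the new C5–C6 bond forms on the ring face that the C1–O bond leaves, the carbinol configuration is relayed to C5 (S), and the alkene moves to C1=C10, where the radical of step 9 will be started.

Step 3
Reactants: 4 ethyl 2-[(1S)-2,6,6-trimethylcyclohex-2-en-1-yl]acetate
Product: 5 2-[(1S)-2,6,6-trimethylcyclohex-2-en-1-yl]acetaldehyde
Conditions: i-Bu2AlH (1.05 equiv), CH2Cl2, −78 °C; aq. Rochelle salt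
Reagents that add atoms: none
Why: Partial ester reduction: at −78 °C the aluminium hemiacetal is stable until work-up, so the aldehyde (C7) is obtained, and C5, β to the carbonyl, cannot epimerise.

Step 4
Reactants: 6 (S)-citronellol [(3S)-3,7-dimethyloct-6-en-1-ol]
Product: 7 (3S)-3,7-dimethyloct-6-en-1-yl pivalate
Conditions: t-BuCOCl, pyridine, DMAP (cat.), CH2Cl2, 0 → 23 °C
Reagents that add atoms: pivaloyl chloride, CC(C)(C)C(Cl)=O
Why: Acylation of the primary alcohol: the pivalate has no α-hydrogen and is hindered, so it should pass through the carbonate, amide-base and complexed-hydride conditions of steps 6 to 8 and is then removed without an extra step by the hydride of step 10.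

Step 5
Reactants: 7 (3S)-3,7-dimethyloct-6-en-1-yl pivalate
Product: 9 (3S)-3-methyl-6-oxohexyl pivalate, via ozonide 8 (not isolated)
Conditions: O3, CH2Cl2, −78 °C; then Me2S, −78 → 23 °C
Reagents that add atoms: ozone, [O-][O+]=O
Why: Ozonolysis of the only alkene with reductive work-up of ozonide 8 gives the aldehyde whose carbon becomes C9, and C13 is not touched.

Step 6
Reactants: 9 (3S)-3-methyl-6-oxohexyl pivalate
Product: 10 (3S)-3-methylhept-6-yn-1-yl pivalate
Conditions: MeC(O)C(N2)P(O)(OMe)2, K2CO3, MeOH, 0 → 23 °C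
Reagents that add atoms: dimethyl (1-diazo-2-oxopropyl)phosphonate, CC(=O)C(=[N+]=[N-])P(=O)(OC)OC
Why: Seyferth–Gilbert homologation with the Ohira–Bestmann reagent adds the carbon that becomes C8 under mild carbonate conditions, which the aldehyde (no α-stereocentre) and the hindered pivalate should tolerate.

Step 7
Reactants: 10 (3S)-3-methylhept-6-yn-1-yl pivalate
Product: 12 methyl (6S)-6-methyl-8-(pivaloyloxy)oct-2-ynoate, via lithium acetylide 11 (not isolated)
Conditions: LiN(i-Pr)2, THF, −78 °C; then ClCO2Me, −78 → 0 °C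
Reagents that add atoms: methyl chloroformate, COC(Cl)=O
Why: The non-nucleophilic amide base deprotonates only the terminal alkyne, and C-acylation of acetylide 11 with the chloroformate installs C17 at the ester level that later makes C8=C9 a radical acceptor.

Step 8
Reactants: 12 methyl (6S)-6-methyl-8-(pivaloyloxy)oct-2-ynoate; 5 2-[(1S)-2,6,6-trimethylcyclohex-2-en-1-yl]acetaldehyde
Product: 15 methyl (2Z,6S)-2-{1-acetoxy-2-[(1S)-2,6,6-trimethylcyclohex-2-en-1-yl]ethyl}-6-methyl-8-(pivaloyloxy)oct-2-enoate (both epimers at the acetoxy carbon C7), via vinylalane 13 (not isolated), via aluminium alkoxide 14 (not isolated)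
Conditions: i-Bu2AlH, N-methylmorpholine N-oxide, THF, 0 °C; then 5, 0 → 23 °C; then Ac2O, pyridine, DMAP (cat.)
Reagents that add atoms: acetic anhydride, CC(=O)OC(C)=O
Why: Vinylalumination–aldol: syn hydroalumination of the ynoate puts aluminium on C8 and hydrogen on C9, the α-alumino enoate 13 adds to aldehyde 5 at C8 with retention so that the C11 chain stays cis to the ester ((Z), the geometry that later sets C9), and the aluminium alkoxide 14 is acetylated in the same flask, the configuration of C7 being irrelevant because step 9 removes it.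

Step 9
Reactants: 15 methyl (2Z,6S)-2-{1-acetoxy-2-[(1S)-2,6,6-trimethylcyclohex-2-en-1-yl]ethyl}-6-methyl-8-(pivaloyloxy)oct-2-enoate
Product: 17 methyl (5S,9R,10S,13S)-15-(pivaloyloxy)labd-7-en-17-oate, via acetoxy ester 16 (not isolated)
Conditions: Fe(acac)3 (30 mol%), PhSiH3, EtOH/(CH2OH)2 (5:1), 0.02 M, 60 °C; then DBU, 23 → 60 °C
Reagents that add atoms: none
Why: The hydride formed from Fe(acac)3 and PhSiH3 transfers a hydrogen atom to C1 of the ring A alkene, the tertiary C10 radical adds to C9 (the β-carbon of the enoate), the C8 radical is reduced by divalent iron to the ester enolate, and acetate leaves C7 by E1cB elimination, completed by DBU for any material that was protonated to 16. The closest known reaction type is the iron-hydride reductive olefin coupling (hydrogen-atom-transfer Giese addition of an alkene to an acrylate), joined to the addition–elimination that radicals undergo with Morita–Baylis–Hillman acetates. Ring B closes in the 6-endo-trig mode, because attack at C8 would have to join two fully substituted carbons and would leave an unstabilised radical on C9. C10 is controlled by C5, whose tether is equatorial while the axial methyl on C4 screens the β face of the radical, so C9 should bond to the α face and give the trans ring fusion, and C9 is controlled by the (Z)-alkene, whose C11 chain lies trans to C7 and becomes equatorial in the chair-like transition state. The step needs hydrogen atom transfer to the electron-rich C1=C10 alkene in preference to the electron-poor enoate, which the polarity of the hydride secures, and it needs the new alkene at C7=C8 only, which the place of the acetoxy group secures. If the C10 radical returned to an alkene by loss of H5, the tetrasubstituted C5=C10 alkene formed would be a poor hydrogen atom acceptor, so such material should stay out of the cyclisation and C5 should not leak.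

Step 10
Reactants: 17 methyl (5S,9R,10S,13S)-15-(pivaloyloxy)labd-7-en-17-oate
Product: 18 (5S,9R,10S,13S)-labd-7-ene-15,17-diol
Conditions: i-Bu2AlH (6 equiv), CH2Cl2, −78 → 0 °C; aq. Rochelle salt
Reagents that add atoms: none
Why: Hydride reduction: i-Bu2AlH reduces the conjugated ester in the 1,2-sense to the allylic alcohol and cleaves the pivalate in the same operation, leaving the trisubstituted alkene and all stereocentres untouched.

Step 11
Reactants: 18 (5S,9R,10S,13S)-labd-7-ene-15,17-diol
Product: 19 (5S,9R,10S,13S)-labd-7-ene-15,17-diyl diacetate (target, CNP0294037.1)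
Conditions: Ac2O, pyridine, DMAP (cat.), CH2Cl2, 23 °C
Reagents that add atoms: acetic anhydride, CC(=O)OC(C)=O
Why: Acetylation of the primary and the primary allylic hydroxyl under basic, non-ionising conditions, in which the C7=C8 alkene does not migrate.

**Compound list**

1 | 2,4,4-trimethylcyclohex-2-en-1-one | O=C1CCC(C)(C)C=C1C | starting material
2 | (1R)-2,4,4-trimethylcyclohex-2-en-1-ol | O[C@@H]1CCC(C)(C)C=C1C | intermediate
3 | ketene acetal: 1-ethoxyvinyl ether of alcohol 2 | C=C(OCC)O[C@@H]1CCC(C)(C)C=C1C | intermediate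
4 | ethyl 2-[(1S)-2,6,6-trimethylcyclohex-2-en-1-yl]acetate | CCOC(=O)C[C@H]1C(C)(C)CCC=C1C | intermediate
5 | 2-[(1S)-2,6,6-trimethylcyclohex-2-en-1-yl]acetaldehyde | O=CC[C@H]1C(C)(C)CCC=C1C | intermediate
6 | (S)-citronellol, (3S)-3,7-dimethyloct-6-en-1-ol | OCC[C@@H](C)CCC=C(C)C | starting material
7 | (3S)-3,7-dimethyloct-6-en-1-yl pivalate | CC(C)(C)C(=O)OCC[C@@H](C)CCC=C(C)C | intermediate
8 | ozonide: (3S)-5-(3,3-dimethyl-1,2,4-trioxolan-5-yl)-3-methylpentyl pivalate | CC(C)(C)C(=O)OCC[C@@H](C)CCC1OOC(C)(C)O1 | intermediate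
9 | (3S)-3-methyl-6-oxohexyl pivalate | CC(C)(C)C(=O)OCC[C@@H](C)CCC=O | intermediate
10 | (3S)-3-methylhept-6-yn-1-yl pivalate | CC(C)(C)C(=O)OCC[C@@H](C)CCC#C | intermediate
11 | lithium acetylide of 10 | CC(C)(C)C(=O)OCC[C@@H](C)CCC#C[Li] | intermediate
12 | methyl (6S)-6-methyl-8-(pivaloyloxy)oct-2-ynoate | CC(C)(C)C(=O)OCC[C@@H](C)CCC#CC(=O)OC | intermediate
13 | vinylalane: methyl (2E,6S)-2-(diisobutylalumanyl)-6-methyl-8-(pivaloyloxy)oct-2-enoate (Al and H-9 cis) | CC(C)(C)C(=O)OCC[C@@H](C)CC/C=C(\C(=O)OC)[Al](CC(C)C)CC(C)C | intermediate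
14 | diisobutylaluminium alkoxide of the aldol adduct (C7–O–Al, (2Z)-alkene) | CC(C)(C)C(=O)OCC[C@@H](C)CC/C=C(\C(=O)OC)C(O[Al](CC(C)C)CC(C)C)C[C@H]1C(C)(C)CCC=C1C | intermediate
15 | methyl (2Z,6S)-2-{1-acetoxy-2-[(1S)-2,6,6-trimethylcyclohex-2-en-1-yl]ethyl}-6-methyl-8-(pivaloyloxy)oct-2-enoate | CC(C)(C)C(=O)OCC[C@@H](C)CC/C=C(\C(=O)OC)C(OC(C)=O)C[C@H]1C(C)(C)CCC=C1C | intermediate
16 | methyl 7-acetoxy-15-(pivaloyloxy)labdan-17-oate with the ring stereocentres of 17 (C7 and C8 epimers) | CC(C)(C)C(=O)OCC[C@@H](C)CC[C@H]1C(C(=O)OC)C(OC(C)=O)C[C@H]2C(C)(C)CCC[C@]12C | intermediate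
17 | methyl (5S,9R,10S,13S)-15-(pivaloyloxy)labd-7-en-17-oate | CC(C)(C)C(=O)OCC[C@@H](C)CC[C@H]1C(C(=O)OC)=CC[C@H]2C(C)(C)CCC[C@]12C | intermediate
18 | (5S,9R,10S,13S)-labd-7-ene-15,17-diol | OCC[C@@H](C)CC[C@H]1C(CO)=CC[C@H]2C(C)(C)CCC[C@]12C | intermediate
19 | (5S,9R,10S,13S)-labd-7-ene-15,17-diyl diacetate | CC(=O)OCC[C@@H](C)CC[C@H]1C(COC(C)=O)=CC[C@H]2C(C)(C)CCC[C@]12C | target

**Step count and risks**

Total step count: 11 steps.
Longest linear sequence: 8 steps (steps 4 to 11, from (S)-citronellol); the ring A branch (steps 1 to 3) joins at step 8.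

Steps most likely to fail:

1. Step 9 (key step). The C10 radical may take up hydrogen before it closes onto the hindered, β-substituted enoate (net hydrogenation of C1=C10), or it may close through the cis-fused transition state. The fallback is a polar closure with late oxidation of C17; it sets out from ester 4 and alkyne 10 and comes back at diol 18.
   - Ester 4 would be reduced with LiAlH4 to 2-[(1S)-2,6,6-trimethylcyclohex-2-en-1-yl]ethan-1-ol F1. I2, PPh3 and imidazole would give (6S)-6-(2-iodoethyl)-1,5,5-trimethylcyclohex-1-ene F2, and zinc dust with LiCl in THF the alkylzinc iodide F3.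
   - Alkyne 10 would be methylated through its lithium acetylide 11 (LiN(i-Pr)2, then MeI) to (3S)-3-methyloct-6-yn-1-yl pivalate F4. Syn hydrozirconation with Cp2Zr(H)Cl should place zirconium on the methyl-bearing carbon and give the alkenylzirconocene chloride F5, and iodine then the vinyl iodide (3S,6E)-7-iodo-3-methyloct-6-en-1-yl pivalate F6.
   - Negishi coupling of F3 with F6 (Pd(PPh3)4, THF) would give (3S,6E)-3,7-dimethyl-9-[(1S)-2,6,6-trimethylcyclohex-2-en-1-yl]non-6-en-1-yl pivalate F7, in which C8=C9 is electron-rich and C17 is a methyl group.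
   - Cation–olefin cyclisation (ClSO3H, 2-nitropropane, −78 °C) should protonate C1, let C9 attack the C10 cation through the chair, and lose H7, giving (5S,9S,10S,13S)-labd-7-en-15-yl pivalate F8.
   - Allylic oxidation of the C17 methyl group (SeO2 cat., t-BuOOH, CH2Cl2) would give (5S,9R,10S,13S)-17-hydroxylabd-7-en-15-yl pivalate F9, and i-Bu2AlH would remove the pivalate to return to 18.

2. Step 8. The α-alumino enoate may isomerise through its allenolate before or during the aldol addition, which would lose the alkene geometry that later sets C9, and leftover hydride may reduce aldehyde 5. The fallback uses a configurationally fixed alkenyl halide and chromium; it sets out from ynoate 12 (with aldehyde 5) and comes back at 15.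
   - Syn hydrostannation of 12 (Bu3SnH, Pd(PPh3)4 cat.) would give methyl (2E,6S)-6-methyl-8-(pivaloyloxy)-2-(tributylstannyl)oct-2-enoate F10.
   - Iodine would exchange tin with retention to methyl (2E,6S)-2-iodo-6-methyl-8-(pivaloyloxy)oct-2-enoate F11.
   - Nozaki–Hiyama–Kishi coupling of F11 with aldehyde 5 (CrCl2, NiCl2 cat., DMF) would give methyl (2Z,6S)-2-{1-hydroxy-2-[(1S)-2,6,6-trimethylcyclohex-2-en-1-yl]ethyl}-6-methyl-8-(pivaloyloxy)oct-2-enoate F12.
   - Acetylation (Ac2O, pyridine, DMAP) would give 15.

3. Step 2. At 140 °C under acid the allylic alcohol may ionise (dehydration to dienes, erosion of optical purity) faster than the [3,3] shift forms the bond next to the quaternary C4. The fallback is an ester-enolate rearrangement near room temperature; it sets out from alcohol 2 and comes back at ester 4.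
   - Alcohol 2 would be acetylated (Ac2O, pyridine) to (1R)-2,4,4-trimethylcyclohex-2-en-1-yl acetate F13.
   - Ireland–Claisen rearrangement (LiN(i-Pr)2, Me3SiCl, THF, −78 °C, then warming) would pass through the silyl ketene acetal F14 and give, with the same suprafacial transfer, the trimethylsilyl ester F15.
   - Aqueous work-up would free 2-[(1S)-2,6,6-trimethylcyclohex-2-en-1-yl]acetic acid F16, and EtI with K2CO3 in DMF would give 4.

Further compounds
F1 | step 9 | 2-[(1S)-2,6,6-trimethylcyclohex-2-en-1-yl]ethan-1-ol | OCC[C@H]1C(C)(C)CCC=C1C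
F2 | step 9 | (6S)-6-(2-iodoethyl)-1,5,5-trimethylcyclohex-1-ene | ICC[C@H]1C(C)(C)CCC=C1C
F3 | step 9 | {2-[(1S)-2,6,6-trimethylcyclohex-2-en-1-yl]ethyl}zinc iodide | I[Zn]CC[C@H]1C(C)(C)CCC=C1C
F4 | step 9 | (3S)-3-methyloct-6-yn-1-yl pivalate | CC(C)(C)C(=O)OCC[C@@H](C)CCC#CC
F5 | step 9 | alkenylzirconocene chloride from F4 (zirconium on the methyl-bearing carbon, cis to the vinyl hydrogen) | CC(C)(C)C(=O)OCC[C@@H](C)CC/C=C(\C)[Zr](Cl)(C1C=CC=C1)C1C=CC=C1
F6 | step 9 | (3S,6E)-7-iodo-3-methyloct-6-en-1-yl pivalate | CC(C)(C)C(=O)OCC[C@@H](C)CC/C=C(\C)I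
F7 | step 9 | (3S,6E)-3,7-dimethyl-9-[(1S)-2,6,6-trimethylcyclohex-2-en-1-yl]non-6-en-1-yl pivalate | CC(C)(C)C(=O)OCC[C@@H](C)CC/C=C(\C)CC[C@H]1C(C)(C)CCC=C1C
F8 | step 9 | (5S,9S,10S,13S)-labd-7-en-15-yl pivalate | CC(C)(C)C(=O)OCC[C@@H](C)CC[C@H]1C(C)=CC[C@H]2C(C)(C)CCC[C@]12C
F9 | step 9 | (5S,9R,10S,13S)-17-hydroxylabd-7-en-15-yl pivalate | CC(C)(C)C(=O)OCC[C@@H](C)CC[C@H]1C(CO)=CC[C@H]2C(C)(C)CCC[C@]12C
F10 | step 8 | methyl (2E,6S)-6-methyl-8-(pivaloyloxy)-2-(tributylstannyl)oct-2-enoate | CC(C)(C)C(=O)OCC[C@@H](C)CC/C=C(\C(=O)OC)[Sn](CCCC)(CCCC)CCCC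
F11 | step 8 | methyl (2E,6S)-2-iodo-6-methyl-8-(pivaloyloxy)oct-2-enoate | CC(C)(C)C(=O)OCC[C@@H](C)CC/C=C(\C(=O)OC)I
F12 | step 8 | methyl (2Z,6S)-2-{1-hydroxy-2-[(1S)-2,6,6-trimethylcyclohex-2-en-1-yl]ethyl}-6-methyl-8-(pivaloyloxy)oct-2-enoate | CC(C)(C)C(=O)OCC[C@@H](C)CC/C=C(\C(=O)OC)C(O)C[C@H]1C(C)(C)CCC=C1C
F13 | step 2 | (1R)-2,4,4-trimethylcyclohex-2-en-1-yl acetate | CC(=O)O[C@@H]1CCC(C)(C)C=C1C
F14 | step 2 | silyl ketene acetal: 1-(trimethylsilyloxy)vinyl ether of alcohol 2 | C=C(O[Si](C)(C)C)O[C@@H]1CCC(C)(C)C=C1C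
F15 | step 2 | trimethylsilyl 2-[(1S)-2,6,6-trimethylcyclohex-2-en-1-yl]acetate | C[Si](C)(C)OC(=O)C[C@H]1C(C)(C)CCC=C1C
F16 | step 2 | 2-[(1S)-2,6,6-trimethylcyclohex-2-en-1-yl]acetic acid | OC(=O)C[C@H]1C(C)(C)CCC=C1C
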